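## Structural features

The target is a flavonol in which a benzene ring A is fused through the C4a–C8a bond to a 4H-pyran-4-one ring C, and a 4-hydroxyphenyl ring B is joined by a single bond to C2. Ring A carries no hydrogen, because C5 bears a hydroxyl hydrogen-bonded to the C4 carbonyl, C6, C7 and C8 bear methoxyls, and C8a bears the ring oxygen O1, so five adjacent ring A carbons are oxygenated. Ring C carries the enolic 3-hydroxyl beside the C4 ketone. There is no stereocentre and no alkene geometry, so the problem is one of regiochemistry and oxidation level only. The fragile parts are the 3-hydroxy-4-pyranone (degraded by base in air), the C5 hydroxyl para to the C8 methoxyl (a latent 5,8-quinone under strong oxidants), and the three methyl ethers, which must survive while a fourth oxygen on the same ring stays a free phenol. The real difficulty is this fully substituted, pentaoxygenated ring A with one hydroxyl set apart from three methoxyls. The key step exploits the fact that C4, C4a and C6, C7 and C8 with their methoxyls make up a 3,4,5-trimethoxybenzoyl group with two equivalent ortho C–H bonds, of which one becomes the C8a–O1 bond by oxidative ring closure while the other, C5–H, is left as the only ring A hydrogen, peri to the C4 carbonyl that can direct its hydroxylation.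

## Logic of the disconnections

8 to 7: the two acetyl–oxygen bonds at O3 and O4' are cut. The free enol and phenol could not pass through the two oxidative steps, and as acetates they are also electron-poor, which those steps need. No skeletal simplification results, but the last step becomes a plain ester cleavage. It must be non-oxidative and mild, because the flavonol anion is air-sensitive.

7 to 5 (through 6): the C5–O bond is cut. In 5 ring A has exactly one hydrogen, and it sits peri to the C4 ketone, the geometry of a ketone-directed C–H oxygenation. The gain is that ring A of 5 needs only three methoxyls, so it can come from a symmetric benzoyl unit. The forward step must use an oxidant that spares the methoxy-rich ring, and the new oxygen must stay masked as an electron-poor ester (6) until the oxidant is gone.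

5 to 4: the O1–C8a bond is cut (the key disconnection). Ring C opens to an acyclic 1,3-diketone whose ring A part is a symmetric trimethoxyphenyl ketone, so no ortho-oxygenated, pentasubstituted acetophenone is needed. The forward step must join the enol oxygen on the ring B side to an ortho carbon of ring A with loss of two hydrogens. It must not close onto ring B and must not oxidise the product further.

4 to 3: the bond between the central carbon (future C3) and its acetoxy oxygen is cut. That carbon is the nucleophilic enol carbon of 3, so the oxygen can arrive as an electrophile from a trivalent iodine acetate donor. The gain is an achiral, unsubstituted 1,3-diketone. The forward step must stop at mono-acetoxylation and leave the arenes alone.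

3 to 1 + 2: the bond between the central carbon and the carbonyl carbon that bears ring B (future C3–C2) is cut, a Claisen-type disconnection into a methyl ketone and an aroyl electrophile. Both pieces are stock arenes, and ring B already carries its oxygen as the acetate needed later. The enolisation must therefore be mild enough to spare an aryl acetate, which points to magnesium/amine soft enolisation and not a hydride base.

## Other disconnections considered

Alternative 1: The cut removes C3–C4 and O1–C2 together, dividing ring C between a ring A quinoketene and a two-carbon enol ether that carries ring B.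
- Forward step: the benzodioxinone 5,6,7,8-tetramethoxy-2,2-dimethyl-4H-1,3-benzodioxin-4-one A1 would extrude its acetonide ketone on heating or irradiation to give the quinoketene 2,3,4,5-tetramethoxy-6-(oxomethylidene)cyclohexa-2,4-dien-1-one A2. A2 would combine in a [4+2] sense with the silyl enol ether (Z)-{[2-(benzyloxy)-1-[4-(benzyloxy)phenyl]ethenyl]oxy}trimethylsilane A3, and loss of silanol would give 3-(benzyloxy)-2-[4-(benzyloxy)phenyl]-5,6,7,8-tetramethoxy-4H-chromen-4-one A4.
- In favour: two bonds and ring C form in one convergent operation, all five ring A oxygens are present from the start, and no C–H oxidation is needed. A stepwise C-acylation followed by O-closure would converge on the same A4, so the mechanism is forgiving.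
- Against: A1 rests on a pentasubstituted salicylic acid that is not a stock compound, so the ring A problem moves to the front of the route. A benzo-fused dioxinone must give up aromaticity to form A2 and should need much harsher activation than a simple dioxinone, which strains A3. Dimerisation of A2 and its capture by traces of water would compete.
- Comparison: on structure it is the better plan for chemoselectivity, since it avoids both oxidative steps. On mechanism it is at least the equal, because acylketene/enol ether pyranone formation is closer precedent than the anodic closure. Its end-game is equal or better: one chelation-controlled Lewis-acid treatment of A4 should cleave the C5 methyl ether and both benzyl ethers. On step economy it is worse, since A1 and A3 each need several steps against five steps in all from 1 and 2.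

Alternative 2: The cut removes the ring A bonds C4a–C5 and C8–C8a, so that the benzene ring is built from a furan diene (C5 to C8) and an alkyne (C4a and C8a).
- Forward step: the siloxyfuran tert-butyl[(3,4-dimethoxyfuran-2-yl)oxy]dimethylsilane A5 would add across the triple bond of the ynone rac-2-(benzyloxy)-1-[4-(benzyloxy)phenyl]pent-4-yne-1,3-dione A6. The oxanorbornadiene would open and aromatise, and desilylation would give the acylhydroquinone rac-2-(benzyloxy)-3-[4-(benzyloxy)phenyl]-1-(2,5-dihydroxy-3,4-dimethoxyphenyl)propane-1,3-dione A7.
- Atom mapping: in A7 the hydroxyl next to the ketone is the C5 hydroxyl, the two methoxyls sit at C6 and C7, the second hydroxyl is at C8, and the only ring hydrogen is on C8a. Either orientation of A5 on A6 leads to the same A7, because both furan termini end as hydroxyls.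
- Onward route: ring C must then be closed at C8a–H. Oxidation of A7 would give the acylquinone rac-2-(benzyloxy)-1-[4-(benzyloxy)phenyl]-3-(4,5-dimethoxy-3,6-dioxocyclohexa-1,4-dien-1-yl)propane-1,3-dione A8. In A8 the quinone C–H carbon is a doubly activated acceptor and no free phenol remains. Conjugate addition of the enol oxygen to that carbon and tautomerisation would give 3-(benzyloxy)-2-[4-(benzyloxy)phenyl]-5,8-dihydroxy-6,7-dimethoxy-4H-chromen-4-one A9. Methylation of the unchelated C8 hydroxyl of A9 and hydrogenolysis of both benzyl ethers would finish the synthesis.
- In favour: the cycloaddition is mild and electronically controlled. The C5 oxygen is present from the benzannulation on and is kept apart from the C8 oxygen by chelation, so no C–H hydroxylation of a methoxy-rich flavone is needed; on this point the alternative is the better plan. Closing ring C by addition of an enol oxygen to an acylquinone rests on ordinary quinone reactivity, which is closer to known chemistry than the anodic closure; here too it is the better.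
- Against: A6 combines an ynone with an enolisable 1,3-diketone and should cyclise by attack of its own enol oxygen on the triple bond to a 4-pyranone before A5 can add. A5 is hydrolytically labile and must be made from a butenolide. A7 is a 2-hydroxyaryl 1,3-diketone, and acid or heat would condense that hydroxyl with the distal ketone. The oxygen meant for C5 would then become O1, and the product would be 3-(benzyloxy)-2-[4-(benzyloxy)phenyl]-6-hydroxy-7,8-dimethoxy-4H-chromen-4-one A10. From A10 the target could be reached only by methylation at O6 and the same C5–H hydroxylation as in the chosen plan. A9 is a 5,8-hydroquinone and would be air-sensitive.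
- Comparison: on structure it sets all five ring A oxygens without a late C–H oxidation and is the better plan there. On mechanism the siloxyfuran benzannulation and the quinone closure both have closer analogy than the anodic step. On step economy and on the stability of intermediates the chosen plan is clearly ahead, since A5 and A6 each need several steps and A6 and A7 each offer a fast unwanted ring closure.

Alternative 3: The cut takes ring A apart into a four-carbon vinylketene and a two-carbon alkyne, before rings C and B exist.
- Forward step: rac-2,3,4-trimethoxycyclobut-2-en-1-one A11 would open on heating to its vinylketene, which would add methoxyethyne A12 in a [2+2] sense. 4π opening of the new cyclobutenone, 6π closure and tautomerisation would give 2,3,4,5-tetramethoxyphenol A13.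
- Atom mapping: in A13 the phenol oxygen is the future O1, the single ring hydrogen marks C4a, and the methoxyl brought by A12 sits at C5. The bonds formed are C4a–C8a, C5–C6 and C8–C8a.
- Onward route: acetylation of A13 at its only free position would give 1-(2-hydroxy-3,4,5,6-tetramethoxyphenyl)ethan-1-one A14. From A14 the flavonol would follow by Baker–Venkataraman or Allan–Robinson chemistry and chelation-controlled demethylation at C5.
- In favour: the regiochemistry follows from ketene and ynol ether polarity, every ring A oxygen is set by a known pericyclic cascade, and no C–H oxidation or electrolysis is needed. Every later step has precedent on polymethoxyflavones, so in certainty of each step this alternative is better than the chosen plan.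
- Against: A11 must be made from a squaric ester and A12 is volatile and unstable. The key step delivers ring A only, so rings C and B still cost four or five steps. The 6'-methoxy-2'-hydroxy pattern tends to divert the Algar–Flynn–Oyamada reaction to aurones, which narrows the choice of ring C methods.
- Comparison: on structure it solves the pentaoxygenated ring at the outset, where the chosen plan does so by two late oxidations. On mechanism it is better understood. On step economy it is far behind, at roughly a dozen steps against five.

Key step: step 3

Remarks on the chemistry:
- 3 is drawn as the diketone but should exist largely as its chelated enol. 4, substituted at the central carbon, should be mainly the diketone and is racemic; its single stereocentre becomes the sp2 carbon C3 in step 3, so no stereocontrol is needed.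
- 2 is taken as a stock reagent (otherwise one step from 4-acetoxybenzoic acid).
- The ring B oxygen is carried as its acetate from the start by soft-enolisation acylation. This avoids a benzyl ether, a hydrogenolysis beside two aryl ketones and a separate phenol acetylation.
- O1 adds a fourth oxygen donor to ring A, so 5 cannot be assumed harder to oxidise at the arene than 4. The protection against over-oxidation is therefore placed in the enolate, which 4 can form and 5 cannot, and in the charge passed.

## Steps

Step 1
Reactants: 1 3,4,5-trimethoxyacetophenone; 2 4-acetoxybenzoyl chloride [4-(chlorocarbonyl)phenyl acetate]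
Product: 3 4-[3-oxo-3-(3,4,5-trimethoxyphenyl)propanoyl]phenyl acetate
Conditions: MgBr2·OEt2 (2.5 equiv), i-Pr2NEt (3 equiv), CH2Cl2, 0 °C to rt; then 1 M HCl
Reagents that add atoms: none
Why: Soft-enolisation C-acylation of a methyl ketone by an acid chloride (Claisen-type 1,3-diketone synthesis through the magnesium enolate). The amine/MgBr2 pair is too mild to attack the aryl acetate, and the chelated magnesium diketonate of 3 resists a second acylation.

Step 2
Reactants: 3 4-[3-oxo-3-(3,4,5-trimethoxyphenyl)propanoyl]phenyl acetate
Product: 4 rac-1-[4-(acetyloxy)phenyl]-1,3-dioxo-3-(3,4,5-trimethoxyphenyl)propan-2-yl acetate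
Conditions: PhI(OAc)2 (1.1 equiv), AcOH, rt
Reagents that add atoms: (diacetoxyiodo)benzene, CC(=O)OI(OC(C)=O)c1ccccc1
Why: Electrophilic α-acetoxylation of a 1,3-diketone enol by a trivalent iodine reagent (enol attack on iodine, then displacement of iodobenzene by acetate at the central carbon). 4 is less enolised and more hindered than 3, which restrains a second acetoxylation, and the new stereocentre forms as the racemate and is erased in step 3.

Step 3
Reactants: 4 rac-1-[4-(acetyloxy)phenyl]-1,3-dioxo-3-(3,4,5-trimethoxyphenyl)propan-2-yl acetate
Product: 5 4-[3-(acetyloxy)-6,7,8-trimethoxy-4-oxo-4H-chromen-2-yl]phenyl acetate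
Conditions: undivided cell, graphite anode, Pt cathode, constant current (about 5 mA cm−2, 2.2 F mol−1), n-Bu4NPF6 (0.1 M), 2,6-lutidine (2 equiv), MeCN/(CF3)2CHOH 4:1, rt, Ar
Reagents that add atoms: none
Why: Proposed new method: with 2,6-lutidine present, the enolate of 4, whose reactive oxygen sits on the carbon bearing ring B, should be oxidised at the anode by one electron (oxidation of the trimethoxyaryl ring to its radical cation would lead to the same species), and that oxygen then bonds to an ortho carbon of the trimethoxyphenyl ring, a position ortho to one methoxyl and para to another, giving a cyclohexadienyl radical stabilised by the methoxyls and the C4 carbonyl. A second anodic electron transfer and loss of the ortho proton to lutidine restore the aromaticity of ring A, while protons are reduced to H2 at the cathode, so no chemical oxidant is consumed. The closest known reaction types are the anodic dehydrogenative lactonisation of biaryl-2-carboxylic acids and the oxidative closure of enol or phenol oxygens onto alkoxy-substituted arenes (benzofurans from α-aryl ketones, dibenzofurans from 2-arylphenols), whereas closure of a 4-pyranone by an enol oxygen onto an unfunctionalised arene C–H has not been shown. Ring C closes in a six-membered mode, formally 6-endo-trig with respect to the C4a–C8a π bond of the arene, and neither the central carbon nor the other enol oxygen can reach ring A except through a four-membered ring. No stereocentre is formed, and the one in 4 becomes the sp2 carbon C3. Chemoselectivity between the two aryl rings is required and should follow from ring A being the electron-rich partner while ring B is deactivated by its acetoxy and acyl groups, and regioselectivity is not at issue because the two ortho positions of ring A are equivalent. Over-oxidation should be held back because 5 has no enol to ionise, so the enolate of 4 is discharged below the potential of either arene, and because the charge is limited to little more than two electrons per molecule.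

Step 4
Reactants: 5 4-[3-(acetyloxy)-6,7,8-trimethoxy-4-oxo-4H-chromen-2-yl]phenyl acetate
Product: 7 4-[3-(acetyloxy)-5-hydroxy-6,7,8-trimethoxy-4-oxo-4H-chromen-2-yl]phenyl acetate, via C5 trifluoroacetate ester 6 (not isolated)
Conditions: [RuCl2(p-cymene)]2 (5 mol %), PhI(OCOCF3)2 (2 equiv), CF3CO2H/(CF3CO)2O 3:1, 80 °C; then aq NaHCO3, rt
Reagents that add atoms: [bis(trifluoroacetoxy)iodo]benzene, O=C(OI(OC(=O)C(F)(F)F)c1ccccc1)C(F)(F)F
Why: Ketone-directed ortho C–H oxygenation with divalent ruthenium, a reaction type established on flavones and chromones: the C4 carbonyl binds ruthenium, the only ring A hydrogen (C5–H) is cleaved to a five-membered ruthenacycle, and oxidation by the trivalent iodine reagent with C–O reductive elimination gives 6. The electron-poor trifluoroacetate shields the new oxygen from oxidation toward the 5,8-quinone, and bicarbonate hydrolyses it much faster than the two acetates.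

Step 5
Reactants: 7 4-[3-(acetyloxy)-5-hydroxy-6,7,8-trimethoxy-4-oxo-4H-chromen-2-yl]phenyl acetate
Product: 8 3,5-dihydroxy-2-(4-hydroxyphenyl)-6,7,8-trimethoxy-4H-chromen-4-one (3,5,4'-trihydroxy-6,7,8-trimethoxyflavone)
Conditions: K2CO3 (3 equiv), degassed MeOH, 0 °C to rt, Ar; then 1 M HCl to pH 3
Reagents that add atoms: none
Why: Base-mediated transesterification (Zemplén-type methanolysis) removes the enol acetate at O3 and the aryl acetate at O4'. The methyl ethers are inert, and exclusion of air protects the flavonol anion.

## Compound list

1 | 3,4,5-trimethoxyacetophenone | CC(=O)c1cc(OC)c(OC)c(OC)c1 | starting material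
2 | 4-acetoxybenzoyl chloride | CC(=O)Oc1ccc(cc1)C(Cl)=O | starting material
3 | 4-[3-oxo-3-(3,4,5-trimethoxyphenyl)propanoyl]phenyl acetate | COc1cc(C(=O)CC(=O)c2ccc(OC(C)=O)cc2)cc(OC)c1OC | intermediate
4 | rac-1-[4-(acetyloxy)phenyl]-1,3-dioxo-3-(3,4,5-trimethoxyphenyl)propan-2-yl acetate | COc1cc(C(=O)C(OC(C)=O)C(=O)c2ccc(OC(C)=O)cc2)cc(OC)c1OC | intermediate
5 | 4-[3-(acetyloxy)-6,7,8-trimethoxy-4-oxo-4H-chromen-2-yl]phenyl acetate | COc1cc2c(=O)c(OC(C)=O)c(-c3ccc(OC(C)=O)cc3)oc2c(OC)c1OC | intermediate
6 | 3-(acetyloxy)-2-[4-(acetyloxy)phenyl]-6,7,8-trimethoxy-4-oxo-4H-chromen-5-yl trifluoroacetate | COc1c(OC)c(OC(=O)C(F)(F)F)c2c(=O)c(OC(C)=O)c(-c3ccc(OC(C)=O)cc3)oc2c1OC | intermediate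
7 | 4-[3-(acetyloxy)-5-hydroxy-6,7,8-trimethoxy-4-oxo-4H-chromen-2-yl]phenyl acetate | COc1c(OC)c(O)c2c(=O)c(OC(C)=O)c(-c3ccc(OC(C)=O)cc3)oc2c1OC | intermediate
8 | 3,5-dihydroxy-2-(4-hydroxyphenyl)-6,7,8-trimethoxy-4H-chromen-4-one | COc1c(OC)c(O)c2c(=O)c(O)c(-c3ccc(O)cc3)oc2c1OC | target

Total step count: 5. Longest linear sequence: 5 steps (1 or 2 to 8).

## Least certain steps

**Step 3 (key step).**
- What may go wrong:
  - The oxidised enol may dimerise or pick up hydrogen instead of closing.
  - Closure may occur at the ipso carbon (para to the central methoxyl), giving a spiro ring with loss of a methyl group.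
  - The methoxy-rich chromone may be oxidised further once formed.
  - The acetyl group may migrate between the neighbouring oxygens of the enolate.
- Fallback (known chemistry, sets out from 1, returns at 5): the C8a–O1 bond is made by substitution of a halide. Ring bromination of 1 (NBS, MeCN, rt) should give 1-(2-bromo-3,4,5-trimethoxyphenyl)ethan-1-one F1. Soft-enolisation acylation with 2 (MgBr2·OEt2, i-Pr2NEt, CH2Cl2) would give 4-[3-(2-bromo-3,4,5-trimethoxyphenyl)-3-oxopropanoyl]phenyl acetate F2. Acetoxylation (PhI(OAc)2, AcOH) would give rac-1-[4-(acetyloxy)phenyl]-3-(2-bromo-3,4,5-trimethoxyphenyl)-1,3-dioxopropan-2-yl acetate F3. Intramolecular Ullmann-type O-arylation of the enolate (CuI, 1,10-phenanthroline, K3PO4, toluene, 90 °C; monovalent copper), an established chromone synthesis from 1-(2-bromoaryl)-1,3-diketones, would then give 5.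

**Step 4.**
- What may go wrong:
  - Cyclometalation may be slow at a C–H flanked by the peri carbonyl and the C6 methoxyl.
  - The iodine reagent may oxidise ring A by electron transfer, with demethylation toward quinones.
  - Acetate may exchange for trifluoroacetate in the hot acid medium. This is harmless, since every ester is cleaved in step 5 and the two steps can be telescoped.
- Fallback (sets out from 5, returns at 8): halogenation then hydroxylation. Electrophilic bromination at the only ring A position (NBS, MeCN; ortho to the C6 methoxyl and para to the C8 methoxyl) should give 4-[3-(acetyloxy)-5-bromo-6,7,8-trimethoxy-4-oxo-4H-chromen-2-yl]phenyl acetate F4. Hydroxylation of the aryl bromide (Pd2(dba)3 as the source of zerovalent palladium, t-BuXPhos, KOH, dioxane/H2O, 100 °C, Ar; then HCl) would install the C5 hydroxyl and hydrolyse both acetates in the same operation, giving 8 directly.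

**Step 1.**
- What may go wrong:
  - The diketonate may be acylated a second time, on oxygen or carbon.
  - Acetyl may transfer from the aryl acetate to the enolate.
  - Enolisation of the electron-rich ketone may be incomplete.
- Fallback (sets out from 1, returns at 3): hydride-base Claisen condensation with an ether-protected ester. 1 with methyl 4-(benzyloxy)benzoate (COC(=O)c1ccc(OCc2ccccc2)cc1) and NaH in THF at reflux, then aqueous HCl, would give 1-[4-(benzyloxy)phenyl]-3-(3,4,5-trimethoxyphenyl)propane-1,3-dione F5. Hydrogenolysis (H2, Pd/C, EtOAc) would give 1-(4-hydroxyphenyl)-3-(3,4,5-trimethoxyphenyl)propane-1,3-dione F6. Phenol acetylation (Ac2O 1.05 equiv, pyridine, 0 °C) would give 3.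

**Step 2.**
- What may go wrong:
  - A second acetoxylation or oxidative cleavage of the diketone.
  - Diversion to an iodonium ylide.
  - Acetyl migration to the enol oxygen.
- Fallback (sets out from 3, returns at 4): halogenation then displacement. Bromination of the enol (NBS 1.0 equiv, CH2Cl2, 0 °C) would give rac-4-[2-bromo-3-oxo-3-(3,4,5-trimethoxyphenyl)propanoyl]phenyl acetate F7. Substitution by acetate (KOAc, DMF/AcOH, rt) would give 4.

## Further compounds

F1 | step 3 | 1-(2-bromo-3,4,5-trimethoxyphenyl)ethan-1-one | CC(=O)c1cc(OC)c(OC)c(OC)c1Br
F2 | step 3 | 4-[3-(2-bromo-3,4,5-trimethoxyphenyl)-3-oxopropanoyl]phenyl acetate | COc1cc(C(=O)CC(=O)c2ccc(OC(C)=O)cc2)c(Br)c(OC)c1OC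
F3 | step 3 | rac-1-[4-(acetyloxy)phenyl]-3-(2-bromo-3,4,5-trimethoxyphenyl)-1,3-dioxopropan-2-yl acetate | COc1cc(C(=O)C(OC(C)=O)C(=O)c2ccc(OC(C)=O)cc2)c(Br)c(OC)c1OC
F4 | step 4 | 4-[3-(acetyloxy)-5-bromo-6,7,8-trimethoxy-4-oxo-4H-chromen-2-yl]phenyl acetate | COc1c(OC)c(Br)c2c(=O)c(OC(C)=O)c(-c3ccc(OC(C)=O)cc3)oc2c1OC
F5 | step 1 | 1-[4-(benzyloxy)phenyl]-3-(3,4,5-trimethoxyphenyl)propane-1,3-dione | COc1cc(C(=O)CC(=O)c2ccc(OCc3ccccc3)cc2)cc(OC)c1OC
F6 | step 1 | 1-(4-hydroxyphenyl)-3-(3,4,5-trimethoxyphenyl)propane-1,3-dione | COc1cc(C(=O)CC(=O)c2ccc(O)cc2)cc(OC)c1OC
F7 | step 2 | rac-4-[2-bromo-3-oxo-3-(3,4,5-trimethoxyphenyl)propanoyl]phenyl acetate | COc1cc(C(=O)C(Br)C(=O)c2ccc(OC(C)=O)cc2)cc(OC)c1OC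
A1 | alternative 1 | 5,6,7,8-tetramethoxy-2,2-dimethyl-4H-1,3-benzodioxin-4-one | CC1(C)OC(=O)c2c(OC)c(OC)c(OC)c(OC)c2O1
A2 | alternative 1 | 2,3,4,5-tetramethoxy-6-(oxomethylidene)cyclohexa-2,4-dien-1-one | O=C=C1C(=O)C(OC)=C(OC)C(OC)=C1OC
A3 | alternative 1 | (Z)-{[2-(benzyloxy)-1-[4-(benzyloxy)phenyl]ethenyl]oxy}trimethylsilane | C[Si](C)(C)O/C(=C\OCc1ccccc1)c1ccc(OCc2ccccc2)cc1
A4 | alternative 1 | 3-(benzyloxy)-2-[4-(benzyloxy)phenyl]-5,6,7,8-tetramethoxy-4H-chromen-4-one | COc1c(OC)c(OC)c2c(=O)c(OCc3ccccc3)c(-c3ccc(OCc4ccccc4)cc3)oc2c1OC
A5 | alternative 2 | tert-butyl[(3,4-dimethoxyfuran-2-yl)oxy]dimethylsilane | COc1coc(O[Si](C)(C)C(C)(C)C)c1OC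
A6 | alternative 2 | rac-2-(benzyloxy)-1-[4-(benzyloxy)phenyl]pent-4-yne-1,3-dione | C#CC(=O)C(OCc1ccccc1)C(=O)c1ccc(OCc2ccccc2)cc1
A7 | alternative 2 | rac-2-(benzyloxy)-3-[4-(benzyloxy)phenyl]-1-(2,5-dihydroxy-3,4-dimethoxyphenyl)propane-1,3-dione | COc1c(OC)c(O)c(C(=O)C(OCc2ccccc2)C(=O)c2ccc(OCc3ccccc3)cc2)cc1O
A8 | alternative 2 | rac-2-(benzyloxy)-1-[4-(benzyloxy)phenyl]-3-(4,5-dimethoxy-3,6-dioxocyclohexa-1,4-dien-1-yl)propane-1,3-dione | COC1=C(OC)C(=O)C(C(=O)C(OCc2ccccc2)C(=O)c2ccc(OCc3ccccc3)cc2)=CC1=O
A9 | alternative 2 | 3-(benzyloxy)-2-[4-(benzyloxy)phenyl]-5,8-dihydroxy-6,7-dimethoxy-4H-chromen-4-one | COc1c(OC)c(O)c2c(=O)c(OCc3ccccc3)c(-c3ccc(OCc4ccccc4)cc3)oc2c1O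
A10 | alternative 2 | 3-(benzyloxy)-2-[4-(benzyloxy)phenyl]-6-hydroxy-7,8-dimethoxy-4H-chromen-4-one | COc1c(O)cc2c(=O)c(OCc3ccccc3)c(-c3ccc(OCc4ccccc4)cc3)oc2c1OC
A11 | alternative 3 | rac-2,3,4-trimethoxycyclobut-2-en-1-one | COC1C(=O)C(OC)=C1OC
A12 | alternative 3 | methoxyethyne | COC#C
A13 | alternative 3 | 2,3,4,5-tetramethoxyphenol | COc1cc(O)c(OC)c(OC)c1OC
A14 | alternative 3 | 1-(2-hydroxy-3,4,5,6-tetramethoxyphenyl)ethan-1-one | CC(=O)c1c(O)c(OC)c(OC)c(OC)c1OC
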